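**Retrosynthetic overview**
- Last bond set free: the C6–OOH is unmasked from an acetone monoperoxyketal; the enone comes from a Claisen–Schmidt condensation of a side-chain-bearing acetophenone with 4-hydroxybenzaldehyde.
- The (R)-peroxide carbon comes from an (S)-allylic alcohol by sulfonate displacement with a peroxide anion (inversion); the alcohol comes from an (S)-6,7-epoxide of geranyl acetate (Shi epoxidation, then epoxide-to-allylic-alcohol isomerisation).
- The aryl–CH2 bond is made by nickel-catalysed reductive coupling of an aryl iodide with the allylic acetate, which keeps the E-geranyl geometry.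
- Key step: the fully differentiated iodo-acetophenone is made in one operation from C2v-symmetric 2-iodo-1,3-dimethoxybenzene by Friedel–Crafts acetylation with chelation-controlled loss of one methyl group.
- No ring is built: both benzene rings are bought, and the only ring formed is the transient oxirane (step 2), opened again in step 3.

Assumption: compounds 1, 4, 9 and 13 and the L-fructose-derived (ent-)Shi ketone are bought; the stereocentre in the target SMILES is read as (R).

**Step 1**
Reactants: 1 2-iodo-1,3-dimethoxybenzene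
Product: 3 1-(2-hydroxy-3-iodo-4-methoxyphenyl)ethan-1-one, via dimethoxy ketone 2 (not isolated)
Conditions: AcCl (1.2 equiv), AlCl3 (3 equiv), CH2Cl2, −10 °C, 1 h, then 35 °C, 4 h; ice/1 M HCl
Reagents that add atoms: acetyl chloride CC(=O)Cl
Why: Friedel–Crafts acylation at C4 (C4 and C6 are equivalent, so the symmetry is broken without a regiochemical choice) is followed by AlCl3 cleavage of only the methoxy group that chelates the new ketone, as known for 1,3-dimethoxybenzenes, and acylating cold first deactivates the ring before the electron-rich C–I carbon can be protonated.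

**Step 2**
Reactants: 4 geranyl acetate [(2E)-3,7-dimethylocta-2,6-dien-1-yl acetate]
Product: 5 [(2E)-5-[(2S)-3,3-dimethyloxiran-2-yl]-3-methylpent-2-en-1-yl] acetate
Conditions: ent-Shi ketone (1,2:4,5-di-O-isopropylidene-β-L-erythro-2,3-hexodiulo-2,6-pyranose, 30 mol%), Oxone (2KHSO5·KHSO4·K2SO4), K2CO3, Bu4NHSO4 (cat.), MeCN/CH2(OMe)2/aq. Na2B4O7 buffer (pH 10.5), −10 → 0 °C, 2 h
Reagents that add atoms: potassium peroxymonosulfate (the oxidising salt of Oxone) [K+].[O-]S(=O)(=O)OO
Why: Shi asymmetric epoxidation, in which the chiral dioxirane attacks only the electron-rich 6,7-alkene (the 2,3-alkene is deactivated by the allylic acetate) and, because the D-fructose ketone gives (R)-epoxides of trisubstituted alkenes, its enantiomer sets (S) at C6 (about 90% ee expected; residual enantiomer can be removed on a chiral phase at 12).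

**Step 3**
Reactants: 5 [(2E)-5-[(2S)-3,3-dimethyloxiran-2-yl]-3-methylpent-2-en-1-yl] acetate
Product: 7 (2E,6S)-6-hydroxy-3,7-dimethylocta-2,7-dien-1-yl acetate, via silyl ether 6 (not isolated)
Conditions: TMSOTf (1.2 equiv), 2,6-lutidine (1.5 equiv), toluene, −78 °C; DBU (2 equiv), −78 °C → rt; then 1 M aq. HCl, THF, 0 °C, 10 min
Reagents that add atoms: trimethylsilyl trifluoromethanesulfonate C[Si](C)(C)OS(=O)(=O)C(F)(F)F (its Me3Si group is carried by 6 only)
Why: Noyori silyl triflate/amidine isomerisation of an epoxide to an allylic alcohol, in which the oxirane opens at the tertiary C7–O bond and a methyl proton is lost, so the C6–O bond is never broken and C6 stays (S), while the primary acetate is inert at low temperature.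

**Step 4**
Reactants: 3 1-(2-hydroxy-3-iodo-4-methoxyphenyl)ethan-1-one and 7 (2E,6S)-6-hydroxy-3,7-dimethylocta-2,7-dien-1-yl acetate
Product: 8 1-[2-hydroxy-3-[(2E,6S)-6-hydroxy-3,7-dimethylocta-2,7-dien-1-yl]-4-methoxyphenyl]ethan-1-one
Conditions: NiCl2(dme) (10 mol%), 4,4'-di-tert-butyl-2,2'-bipyridine (10 mol%), Zn dust (2.5 equiv), THF/DMA 4:1, 40 °C, 16 h
Reagents that add atoms: none
Why: Nickel-catalysed reductive cross-electrophile coupling of an aryl halide with an allylic acetate (Zn as terminal reductant), in which the arylnickel species takes up the allyl unit and reductive elimination at the unhindered CH2 terminus gives the linear E product without touching the ketone, the phenol, the secondary alcohol or the remote stereocentre.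

**Step 5**
Reactants: 9 2,3-dimethylbut-2-ene
Product: 10 2-methoxypropan-2-yl hydroperoxide
Conditions: O3, MeOH/CH2Cl2 1:4, −78 °C; N2 purge; volatiles removed at 0 °C (small scale, behind a shield, used at once)
Reagents that add atoms: ozone [O-][O+]=O; methanol CO
Why: Ozonolysis with solvent trapping (Criegee mechanism), in which the primary ozonide splits into acetone and acetone O-oxide and methanol adds to the carbonyl oxide to give the α-methoxy hydroperoxide, with no stereocentre involved.

**Step 6**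
Reactants: 8 1-[2-hydroxy-3-[(2E,6S)-6-hydroxy-3,7-dimethylocta-2,7-dien-1-yl]-4-methoxyphenyl]ethan-1-one and 10 2-methoxypropan-2-yl hydroperoxide
Product: 12 1-[2-hydroxy-4-methoxy-3-[(2E,6R)-6-[(2-methoxypropan-2-yl)peroxy]-3,7-dimethylocta-2,7-dien-1-yl]phenyl]ethan-1-one, via mesylate 11 (not isolated)
Conditions: Ms2O (1.3 equiv), Et3N (2 equiv), CH2Cl2, −40 °C, 30 min; cannulated into 10 (4 equiv) + CsOH·H2O (3.5 equiv), DMF, −20 → 0 °C, 4 h
Reagents that add atoms: methanesulfonic anhydride CS(=O)(=O)OS(C)(=O)=O (its mesyl group is carried by 11 only)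
Why: Dussault-type SN2 displacement of a secondary sulfonate by an α-effect peroxide anion (inversion as in the Williams–Mosher hydroperoxide synthesis), in which the aliphatic alcohol is mesylated ahead of the hindered, hydrogen-bonded phenol and back-side attack of the caesium peroxide turns (S) into (R), the perketal then masking the hydroperoxide for the aldol step.

**Step 7**
Reactants: 12 1-[2-hydroxy-4-methoxy-3-[(2E,6R)-6-[(2-methoxypropan-2-yl)peroxy]-3,7-dimethylocta-2,7-dien-1-yl]phenyl]ethan-1-one and 13 4-hydroxybenzaldehyde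
Product: 15 (2E)-1-[2-hydroxy-4-methoxy-3-[(2E,6R)-6-[(2-methoxypropan-2-yl)peroxy]-3,7-dimethylocta-2,7-dien-1-yl]phenyl]-3-(4-hydroxyphenyl)prop-2-en-1-one, via aldol 14 (not isolated)
Conditions: KOH (50% aq., 10 equiv), EtOH, 0 °C → rt, 36 h; cold aq. NH4Cl to pH 7
Reagents that add atoms: none
Why: Claisen–Schmidt condensation (aldol addition, then E1cB dehydration) gives the thermodynamically favoured E enone, the perketal being a dialkyl peroxide that is itself made under hydroxide, so no peroxide anion is present to epoxidise the enone and C6 is not affected.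

**Step 8**
Reactants: 15 (2E)-1-[2-hydroxy-4-methoxy-3-[(2E,6R)-6-[(2-methoxypropan-2-yl)peroxy]-3,7-dimethylocta-2,7-dien-1-yl]phenyl]-3-(4-hydroxyphenyl)prop-2-en-1-one
Product: 16 (2E)-1-[3-[(2E,6R)-6-hydroperoxy-3,7-dimethylocta-2,7-dien-1-yl]-2-hydroxy-4-methoxyphenyl]-3-(4-hydroxyphenyl)prop-2-en-1-one (CNP0163229.1)
Conditions: PPTS (0.2 equiv), MeOH, 0 °C → rt, 3 h; NaHCO3; chromatography in dim light
Reagents that add atoms: none
Why: Acid-catalysed transketalisation, in which methanol takes the acetone unit as 2,2-dimethoxypropane and frees the hydroperoxide without breaking the C6–O bond, so (R) is kept, under conditions too mild for flavanone closure, Hock cleavage or chroman formation.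

**Compound list**
1 | 2-iodo-1,3-dimethoxybenzene | COc1cccc(OC)c1I | starting material
2 | 1-(3-iodo-2,4-dimethoxyphenyl)ethan-1-one | CC(=O)c1ccc(OC)c(I)c1OC | intermediate
3 | 1-(2-hydroxy-3-iodo-4-methoxyphenyl)ethan-1-one | CC(=O)c1ccc(OC)c(I)c1O | intermediate
4 | geranyl acetate, (2E)-3,7-dimethylocta-2,6-dien-1-yl acetate | CC(=O)OC/C=C(\C)CCC=C(C)C | starting material
5 | [(2E)-5-[(2S)-3,3-dimethyloxiran-2-yl]-3-methylpent-2-en-1-yl] acetate | CC(=O)OC/C=C(\C)CC[C@@H]1OC1(C)C | intermediate
6 | (2E,6S)-3,7-dimethyl-6-[(trimethylsilyl)oxy]octa-2,7-dien-1-yl acetate | CC(=O)OC/C=C(\C)CC[C@H](O[Si](C)(C)C)C(C)=C | intermediate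
7 | (2E,6S)-6-hydroxy-3,7-dimethylocta-2,7-dien-1-yl acetate | CC(=O)OC/C=C(\C)CC[C@H](O)C(C)=C | intermediate
8 | 1-[2-hydroxy-3-[(2E,6S)-6-hydroxy-3,7-dimethylocta-2,7-dien-1-yl]-4-methoxyphenyl]ethan-1-one | CC(=O)c1ccc(OC)c(C/C=C(\C)CC[C@H](O)C(C)=C)c1O | intermediate
9 | 2,3-dimethylbut-2-ene | CC(C)=C(C)C | starting material
10 | 2-methoxypropan-2-yl hydroperoxide | COC(C)(C)OO | intermediate
11 | (3S,6E)-8-(3-acetyl-2-hydroxy-6-methoxyphenyl)-2,6-dimethylocta-1,6-dien-3-yl methanesulfonate | CC(=O)c1ccc(OC)c(C/C=C(\C)CC[C@H](OS(C)(=O)=O)C(C)=C)c1O | intermediate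
12 | 1-[2-hydroxy-4-methoxy-3-[(2E,6R)-6-[(2-methoxypropan-2-yl)peroxy]-3,7-dimethylocta-2,7-dien-1-yl]phenyl]ethan-1-one | CC(=O)c1ccc(OC)c(C/C=C(\C)CC[C@@H](OOC(C)(C)OC)C(C)=C)c1O | intermediate
13 | 4-hydroxybenzaldehyde | O=Cc1ccc(O)cc1 | starting material
14 | 3-hydroxy-1-[2-hydroxy-4-methoxy-3-[(2E,6R)-6-[(2-methoxypropan-2-yl)peroxy]-3,7-dimethylocta-2,7-dien-1-yl]phenyl]-3-(4-hydroxyphenyl)propan-1-one (both carbinol epimers) | C=C(C)[C@@H](CC/C(C)=C/Cc1c(OC)ccc(C(=O)CC(O)c2ccc(O)cc2)c1O)OOC(C)(C)OC | intermediate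
15 | (2E)-1-[2-hydroxy-4-methoxy-3-[(2E,6R)-6-[(2-methoxypropan-2-yl)peroxy]-3,7-dimethylocta-2,7-dien-1-yl]phenyl]-3-(4-hydroxyphenyl)prop-2-en-1-one | C=C(C)[C@@H](CC/C(C)=C/Cc1c(OC)ccc(C(=O)/C=C/c2ccc(O)cc2)c1O)OOC(C)(C)OC | intermediate
16 | (2E)-1-[3-[(2E,6R)-6-hydroperoxy-3,7-dimethylocta-2,7-dien-1-yl]-2-hydroxy-4-methoxyphenyl]-3-(4-hydroxyphenyl)prop-2-en-1-one | C=C(C)[C@@H](CC/C(C)=C/Cc1c(OC)ccc(C(=O)/C=C/c2ccc(O)cc2)c1O)OO | target

**Step count**
Total: 8 steps (the one-step preparation of peroxide reagent 10 included). Longest linear sequence: 6 steps (4 → 5 → 7 → 8 → 12 → 15 → 16).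

**Three steps most likely to fail**

Step 1. The iodine sits between two methoxy groups and may be lost or migrate under AlCl3/HCl. The fallback sets out from 1 and comes back at 3 without any Friedel–Crafts chemistry. Mono-demethylation (BBr3, 1.0 equiv, CH2Cl2, −78 → 0 °C) breaks the symmetry at oxygen and gives 2-iodo-3-methoxyphenol F1. Magnesium-templated ortho-formylation (MgCl2, Et3N, paraformaldehyde, MeCN, reflux) gives 2-hydroxy-3-iodo-4-methoxybenzaldehyde F2. MeMgBr (2.2 equiv, THF, 0 °C) gives 1-(2-hydroxy-3-iodo-4-methoxyphenyl)ethan-1-ol F3, and MnO2 (CH2Cl2, rt) oxidises this benzylic alcohol to 3.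

Step 4. The aryl iodide carries two ortho substituents and a free phenol, and E/Z leakage through the allylnickel species is possible. The fallback sets out from 7 and 3 and comes back at 8. Acetate 7 is borylated (B2pin2, Pd2(dba)3, DMSO, 50 °C) to (3S,6E)-2,6-dimethyl-8-(4,4,5,5-tetramethyl-1,3,2-dioxaborolan-2-yl)octa-1,6-dien-3-ol F4. F4 is then joined to 3 by an α-selective Suzuki–Miyaura coupling (Pd(OAc)2, bulky dialkylbiarylphosphine, K3PO4, THF/H2O, 40 °C), so the iodide meets a nucleophilic allylboron partner instead of a second electrophile.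

Step 6. The secondary allylic mesylate may react by SN2' or ionise, and the peroxide anion may attack the aryl ketone. The fallback sets out from 3 and 4 and comes back at 12. 3 is coupled with geranyl acetate 4 under the step 4 conditions to give 1-[3-[(2E)-3,7-dimethylocta-2,6-dien-1-yl]-2-hydroxy-4-methoxyphenyl]ethan-1-one F5. Schenck ene photo-oxygenation (O2, tetraphenylporphyrin, visible light, CH2Cl2, 0 °C) and chromatographic removal of the regioisomeric hydroperoxides gives racemic 1-[3-[(2E)-6-hydroperoxy-3,7-dimethylocta-2,7-dien-1-yl]-2-hydroxy-4-methoxyphenyl]ethan-1-one F6. 2-Methoxypropene/PPTS (CH2Cl2, 0 °C) converts it into racemic 1-[2-hydroxy-4-methoxy-3-[(2E)-6-[(2-methoxypropan-2-yl)peroxy]-3,7-dimethylocta-2,7-dien-1-yl]phenyl]ethan-1-one F7, from which the (R)-enantiomer 12 is taken by preparative HPLC on a chiral stationary phase.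

**Further compounds**
F1 | step 1 | 2-iodo-3-methoxyphenol | COc1cccc(O)c1I
F2 | step 1 | 2-hydroxy-3-iodo-4-methoxybenzaldehyde | O=Cc1ccc(OC)c(I)c1O
F3 | step 1 | 1-(2-hydroxy-3-iodo-4-methoxyphenyl)ethan-1-ol (racemic) | CC(O)c1ccc(OC)c(I)c1O
F4 | step 4 | (3S,6E)-2,6-dimethyl-8-(4,4,5,5-tetramethyl-1,3,2-dioxaborolan-2-yl)octa-1,6-dien-3-ol | CC1(C)OB(C/C=C(\C)CC[C@H](O)C(C)=C)OC1(C)C
F5 | step 6 | 1-[3-[(2E)-3,7-dimethylocta-2,6-dien-1-yl]-2-hydroxy-4-methoxyphenyl]ethan-1-one | CC(=O)c1ccc(OC)c(C/C=C(\C)CCC=C(C)C)c1O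
F6 | step 6 | 1-[3-[(2E)-6-hydroperoxy-3,7-dimethylocta-2,7-dien-1-yl]-2-hydroxy-4-methoxyphenyl]ethan-1-one (racemic) | CC(=O)c1ccc(OC)c(C/C=C(\C)CCC(OO)C(C)=C)c1O
F7 | step 6 | 1-[2-hydroxy-4-methoxy-3-[(2E)-6-[(2-methoxypropan-2-yl)peroxy]-3,7-dimethylocta-2,7-dien-1-yl]phenyl]ethan-1-one (racemic) | CC(=O)c1ccc(OC)c(C/C=C(\C)CCC(OOC(C)(C)OC)C(C)=C)c1O
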